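**Numbering used throughout:** 1 olivetol; 2 its dimethyl ether; 3 the aldehyde; 4 the aryl formate (not isolated); 5 the ring B phenol; 6 methyl but-2-ynoate; 7 the aryloxycrotonate; 8 4-methoxy-6-methyl-2-pyrone; 9 1-iodobutane; 10 4-methoxy-6-pentyl-2-pyrone; 11 the pyrone adduct (not isolated); 12 the keto ester (not isolated); 13 the isocoumarin with ring B as its dimethyl ether; 14 the target.

Remark: 8 is taken as a purchasable compound, and 7 is drawn as the E isomer although either geometry would give the same dienolate in step 6.

## Analysis of the target

Target 14 is a 3-pentylisocoumarin in which benzene ring A (C4a, C5 to C8, C8a) is fused to an enol lactone (C1, O2, C3, C4), with a free hydroxyl on C6 and, on C8, an ether oxygen bound to C1' of ring B, a 2,4-dihydroxy-6-pentylphenyl group. The molecule has no stereocentre and no stereogenic double bond, so stereochemistry enters only through the geometry of an intermediate enol ether, which is erased later. The sensitive groups are the enol lactone, which hydroxide or alkoxide opens, and the three phenols; ring B, with three oxygens and an alkyl group, oxidises easily once free and is therefore unmasked last. The hard part is the diaryl ether: its oxygen sits on C1' between the C2' oxygen and the C6' pentyl chain and on C8 next to the peri lactone carbonyl, and both rings are electron rich, so substitution at either arene carbon is unattractive. In addition, the C6 oxygen has to be told apart from the two on ring B. The strategy rests on the alternating, acetate-type oxygen pattern of ring A and the lactone: C3 with its pentyl group, C4, C4a, C5 and C6 with its oxygen map onto C6, C5, C4, C3 and C2 of pyrone 10, whose ring oxygen becomes O2 and whose carbonyl oxygen becomes the C6 hydroxyl. C7, C8 with its aryloxy group, C8a and C1 map onto C4, C3, C2 and C1 of crotonate 7, so that only the bonds C4a–C8a, C6–C7 and C1–O2 remain to be made.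

## Retrosynthetic reasoning

**14 ⇒ 13.** The two O–CH3 bonds on C2' and C4' are cut. Ring B is carried as its dimethyl ether because these groups have to survive electrophilic formylation, a peracid, lithium amides and the anionic cascade. The forward step is a Lewis-acid ether cleavage that must leave the diaryl ether and the lactone alone. The C6 hydroxyl needs no protection because it is created free in the preceding step.

**13 ⇒ 7 + 10.** The bonds C4a–C8a, C6–C7 and C1–O2 are cut. This takes the whole bicycle apart while the hindered ether oxygen stays attached to a simple enol ether carbon; cutting the diaryl ether itself would instead demand substitution at an arene carbon flanked by two ortho groups. Two rings and three skeletal bonds are gained, and the C6 oxygen comes out differentiated from those of ring B. Forward, the dienolate of 7 must bond through its α-carbon to C4 of 10, where the methoxy group leaves, and through its γ-carbon to the lactone carbonyl C2, which opens the old ring. The enolate oxygen thereby released must then acylate the ester of 7.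

**7 ⇒ 5 + 6.** The vinyl C–O bond at the future C8 is cut. The crowded phenol oxygen of 5 is then joined to an unhindered sp carbon of 6 by conjugate addition, and no arene carbon is substituted. The forward reaction has to add oxygen, not carbon, and should settle on one alkene geometry, although both would serve.

**5 ⇒ 3 (through 4).** The C1'–O bond is traced back to a C1'–CHO bond. A formyl group can be placed regioselectively between a methoxy group and the pentyl chain, and an oxidative aryl migration then turns it into the phenol oxygen. The forward step needs aryl rather than hydride migration.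

**3 ⇒ 2 ⇒ 1.** The C1'–CHO bond and the two O–CH3 bonds are cut. Formylation of 2 must go para to one methoxy group and next to the pentyl chain, not between the two methoxy groups. Methylation of 1 is unproblematic.

**10 ⇒ 8 + 9.** The bond between the first and second carbon of the pentyl chain is cut. The methyl group of 8 is the most acidic carbon of that pyrone, so its anion can be alkylated with 9. The forward step must stop at monoalkylation.

## Alternatives that were turned down

**Alternative 1:** three-component assembly on a ring A aryne. The C8–O bond and the C8a–C1 bond are cut together. In the forward direction a fluoride source would unmask the C8–C8a aryne from 3-(hept-1-yn-1-yl)-5-methoxy-2-(trimethylsilyl)phenyl trifluoromethanesulfonate A2 under an atmosphere of carbon dioxide A3. The potassium salt of 5 would add to C8, and the aryl anion left on C8a would be carboxylated by A3 to give 2-(2,4-dimethoxy-6-pentylphenoxy)-6-(hept-1-yn-1-yl)-4-methoxybenzoic acid A1. A1 would then be cyclised onto its alkyne and demethylated.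
- For it: the ether forms at an sp-type aryne carbon, so steric crowding matters as little as in the chosen route. Each elementary event belongs to an established reaction class, which makes it stronger on precedent.
- Against it: A2 needs a multistep silyl triflate synthesis plus an alkyne coupling. The site of phenoxide attack rests only on the modest inductive bias of the alkynyl group. The aryl anion must take A3 faster than a proton. A1 still has to close 6-endo rather than 5-exo, and three methyl ethers remain.
- Comparison: its key step makes two bonds and no ring, where the chosen step makes three bonds and both rings from fragments that are each at most four steps from purchasable material.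

**Alternative 2:** Diels–Alder construction of ring A from a siloxydiene and an alkynyl aryl ether. The bonds C7–C8 and C4a–C8a are cut. Forward, (E)-4-methoxy-2-(trimethylsilyloxy)penta-1,3-diene A6 would be heated with methyl 3-(2,4-dimethoxy-6-pentylphenoxy)prop-2-ynoate A5, the unsubstituted terminus of A6 bonding to the aryloxy-bearing carbon of A5. Loss of the methoxy group and of the silyl group should then give methyl 2-(2,4-dimethoxy-6-pentylphenoxy)-4-hydroxy-6-methylbenzoate A4.
- For it: the regiochemistry of a polarised diene with a polarised alkyne is well understood and more predictable than the pairing the chosen key step needs. The ether bond is again made away from any arene carbon.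
- Against it: the aryloxy group donates into the β-carbon of A5 and makes it a poor dienophile. A6 has a fully substituted terminus, which slows the cycloaddition. A5 needs an alkynyl ether synthesis from 5. A4 contains only ring A, so phenol protection, lateral lithiation, acylation, lactonisation and deprotection must follow.
- Comparison: it is safer in regiochemistry but four to five steps longer after the key step, because the lactone ring is not formed.

**Alternative 3:** ring B built last on the ether oxygen by a Danheiser benzannulation. The bonds C5'–C6', C2'–C3', C4'–C5' and C1'–C2' are cut, so that ring B is assembled from a diazoketone and an alkyne. Forward, (E)-1-diazo-3-{[(6-methoxy-1-oxo-3-pentyl-1H-isochromen-8-yl)oxy]methylidene}octan-2-one A8 would be irradiated together with ethoxyethyne A9 and the mixture then heated. Wolff rearrangement of A8, [2+2] addition of A9 to the ketene so formed, four-electron ring opening and six-electron ring closure should deliver 8-(4-ethoxy-2-hydroxy-6-pentylphenoxy)-6-methoxy-3-pentyl-1H-isochromen-1-one A7.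
- For it: every substituent of ring B in A7 is placed unambiguously by the polarity of A9, a point on which it is stronger than the chosen route, and no hindered coupling is needed.
- Against it: A8 requires the complete ring A isocoumarin with a free C8 hydroxyl first, then enol ether formation and a diazoketone synthesis. The isocoumarin chromophore of A8 absorbs during the irradiation, and A9 is volatile and must be used in excess. The ethyl ether and the methyl ether of A7 must still be cleaved at the end.
- Comparison: the longest linear sequence would be roughly twice that of the chosen route, which offers convergence and a single ring-forming step in exchange for a less certain regiochemistry.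

Key step: step 6

## Route

Step 1
Reactants: 1 olivetol (5-pentylbenzene-1,3-diol)
Product: 2 1,3-dimethoxy-5-pentylbenzene
Conditions: Me2SO4, K2CO3, acetone, reflux
Reagents that add atoms: dimethyl sulfate, COS(=O)(=O)OC
Why: Williamson O-methylation of both phenols; K2CO3 is basic enough for a resorcinol and dimethyl sulfate alkylates oxygen, not the ring, in acetone.

Step 2
Reactants: 2 1,3-dimethoxy-5-pentylbenzene
Product: 3 2,4-dimethoxy-6-pentylbenzaldehyde
Conditions: POCl3, DMF, 0 → 60 °C; then H2O, 50 °C
Reagents that add atoms: N,N-dimethylformamide, CN(C)C=O; water, O
Why: Vilsmeier–Haack formylation; the chloroiminium ion should attack para to one methoxy group and ortho to the other, next to the pentyl chain, rather than the more crowded position between the two methoxy groups, which is the pattern ring B needs.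

Step 3
Reactants: 3 2,4-dimethoxy-6-pentylbenzaldehyde
Product: 5 2,4-dimethoxy-6-pentylphenol, via aryl formate 4 (not isolated)
Conditions: mCPBA, CH2Cl2, 0 °C → rt; wash (aq Na2SO3, NaHCO3); then K2CO3 (cat.), MeOH, rt
Reagents that add atoms: 3-chloroperoxybenzoic acid (mCPBA), OOC(=O)c1cccc(Cl)c1
Why: Baeyer–Villiger (Dakin-type) oxidation; the electron-rich, di-ortho-substituted aryl group should migrate in preference to hydride to give formate 4. Mild methanolysis frees the phenol only after the peracid has been removed and does not touch the methyl ethers.

Step 4
Reactants: 5 2,4-dimethoxy-6-pentylphenol; 6 methyl but-2-ynoate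
Product: 7 methyl (E)-3-(2,4-dimethoxy-6-pentylphenoxy)but-2-enoate
Conditions: DABCO (0.2 eq), MeCN, 60 °C
Reagents that add atoms: none
Why: Amine-catalysed oxa-Michael addition of a phenol to an alkynoate; the phenoxide attacks the unhindered sp carbon C3, so the crowded oxygen never has to substitute an arene carbon. Reversible addition should settle on the E isomer with ester and aryloxy group trans.

Step 5
Reactants: 8 4-methoxy-6-methyl-2H-pyran-2-one; 9 1-iodobutane
Product: 10 4-methoxy-6-pentyl-2H-pyran-2-one
Conditions: LiN(iPr)2 (1.1 eq), THF–DMPU, −78 °C; 9, −78 → −20 °C
Reagents that add atoms: none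
Why: Lateral lithiation of the 6-methyl group of a 4-methoxy-2-pyrone gives a vinylogous enolate that a primary iodide alkylates on carbon by SN2. Monoalkylation is favoured because the new CH2 group is less acidic than the methyl group of 8.

Step 6
Reactants: 7 methyl (E)-3-(2,4-dimethoxy-6-pentylphenoxy)but-2-enoate; 10 4-methoxy-6-pentyl-2H-pyran-2-one
Product: 13 8-(2,4-dimethoxy-6-pentylphenoxy)-6-hydroxy-3-pentyl-1H-isochromen-1-one, via pyrone adduct 11 (not isolated), via keto ester 12 (not isolated)
Conditions: 7, LiN(iPr)2 (1.05 eq), THF, −78 °C; 10 (1.1 eq), −78 °C → rt, then 60 °C; aq HCl; then TsOH·H2O (cat.), PhMe, 80 °C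
Reagents that add atoms: none
Why: Proposed new method: LiN(iPr)2 removes a proton from the methyl group of 7, which lies cis to the ester, and the α-carbon of the resulting lithium dienolate adds to C4 of 10, the vinylogous ester carbon, with loss of the methoxy group to give 11 (bond C8a–C4a). The α-hydrogen of 11, acidified by the ester and, through the pyrone, by the lactone carbonyl, is removed by the lithium methoxide set free, and the CH2 terminus of this trienolate attacks the lactone carbonyl (bond C7–C6), a 6-exo-trig closure of ring A that can also be read as a disrotatory six-electron electrocyclisation; the adduct collapses by expelling the enolate oxygen on the pentyl-bearing carbon, and the dienone tautomerises to the C6 phenoxide, the anion of 12. The enolate oxygen, held cis to the arene because the pyrone ring fixed that geometry, can acylate the neighbouring methyl ester in a second 6-exo-trig closure (bond C1–O2); since the C6 phenoxide, para to the ester, slows this once ring A is aromatic, whatever 12 remains is closed with TsOH, a standard enol lactonisation. The closest known reaction types are the Staunton–Weinreb annulation, in which a stabilised carbanion enters a 4-methoxy-2-pyrone at C4 and a Claisen closure follows, and the base-induced recyclisation of opened pyrones to resorcylates; neither has been run with an ester dienolate so that the pyrone is opened and a new lactone is closed in the same operation. No stereocentre survives, since the one centre of 11 is lost on deprotonation. The step needs the α-carbon of the dienolate to pair with C4 and the γ-carbon with C2; the same pairing in the reverse order, γ-acylation at C2 followed by α-closure on C4, would also end in 12. The substrate secures the second half of this: C4 carries the only leaving group on a conjugate position, and once C8a–C4a exists the pyrone C3 carbanion could reach the ester only through a four-membered ring, so the Claisen channel is shut and the only six-membered closure left is γ onto C2. The choice between α and γ in the first bond is not fixed by structure and is steered only by using the lithium dienolate as a contact ion pair in THF at −78 °C without donor cosolvent.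

Step 7
Reactants: 13 8-(2,4-dimethoxy-6-pentylphenoxy)-6-hydroxy-3-pentyl-1H-isochromen-1-one
Product: 14 8-(2,4-dihydroxy-6-pentylphenoxy)-6-hydroxy-3-pentyl-1H-isochromen-1-one
Conditions: BBr3 (6 eq), CH2Cl2, −78 → 0 °C; then H2O
Reagents that add atoms: none
Why: Lewis-acid cleavage of aryl methyl ethers; bromide removes each methyl group by SN2 from the boron-bound oxygen, while the diaryl ether has no sp3 carbon to attack and the lactone should survive at low temperature. An excess is used because the C6 phenol and the lactone carbonyl also bind boron.

## Compound list

1 | olivetol (5-pentylbenzene-1,3-diol) | CCCCCc1cc(O)cc(O)c1 | starting material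
2 | 1,3-dimethoxy-5-pentylbenzene | CCCCCc1cc(OC)cc(OC)c1 | intermediate
3 | 2,4-dimethoxy-6-pentylbenzaldehyde | CCCCCc1cc(OC)cc(OC)c1C=O | intermediate
4 | 2,4-dimethoxy-6-pentylphenyl formate | CCCCCc1cc(OC)cc(OC)c1OC=O | intermediate
5 | 2,4-dimethoxy-6-pentylphenol | CCCCCc1cc(OC)cc(OC)c1O | intermediate
6 | methyl but-2-ynoate | CC#CC(=O)OC | starting material
7 | methyl (E)-3-(2,4-dimethoxy-6-pentylphenoxy)but-2-enoate | COC(=O)/C=C(/Oc1c(OC)cc(OC)cc1CCCCC)C | intermediate
8 | 4-methoxy-6-methyl-2H-pyran-2-one | Cc1cc(OC)cc(=O)o1 | starting material
9 | 1-iodobutane | CCCCI | starting material
10 | 4-methoxy-6-pentyl-2H-pyran-2-one | CCCCCc1cc(OC)cc(=O)o1 | intermediate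
11 | methyl 3-(2,4-dimethoxy-6-pentylphenoxy)-2-(2-oxo-6-pentyl-2H-pyran-4-yl)but-3-enoate (racemic; the centre is lost on deprotonation) | COC(=O)C(C(=C)Oc1c(OC)cc(OC)cc1CCCCC)c1cc(=O)oc(CCCCC)c1 | intermediate
12 | methyl 2-(2,4-dimethoxy-6-pentylphenoxy)-4-hydroxy-6-(2-oxoheptyl)benzoate | COC(=O)c1c(CC(=O)CCCCC)cc(O)cc1Oc1c(OC)cc(OC)cc1CCCCC | intermediate
13 | 8-(2,4-dimethoxy-6-pentylphenoxy)-6-hydroxy-3-pentyl-1H-isochromen-1-one | CCCCCc1cc2cc(O)cc(Oc3c(OC)cc(OC)cc3CCCCC)c2c(=O)o1 | intermediate
14 | 8-(2,4-dihydroxy-6-pentylphenoxy)-6-hydroxy-3-pentyl-1H-isochromen-1-one | CCCCCc1cc2cc(O)cc(Oc3c(O)cc(O)cc3CCCCC)c2c(=O)o1 | target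

## Step count and least certain steps

Total: 7 steps. Longest linear sequence: 6 steps (steps 1, 2, 3, 4, 6, 7); the pyrone branch joins after step 5.

**Step 6 (key step, proposed new method).** The most likely failure is wrong site selection in the first bond. Ester dienolates with an oxygen on the β-carbon often react through the γ-carbon. Entry of the γ-carbon at C4, followed by Claisen closure of the pyrone C3 carbanion on the ester (the known annulation channel), would exchange the positions of the hydroxyl and the aryloxy group on ring A without changing the formula, so the constitution of 13 would have to be secured by two-dimensional NMR correlation before going on. Entry of the γ-carbon at C4 followed by attack of the α-carbon on C2 would leave the ester and the ketone side chain too far apart to lactonise. A second failure is proton transfer: the dienolate may act as a base toward the very acidic 11 or toward the side-chain CH2 group of 10, so that conversion stalls; a second equivalent of dienolate would then be tried, with recovery of 7.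

Fallback by known chemistry, setting out from phenol 5 and coming back to the route at target 14: purchasable methyl 2-hydroxy-4-methoxy-6-methylbenzoate is converted with Tf2O and pyridine into methyl 4-methoxy-2-methyl-6-[(trifluoromethylsulfonyl)oxy]benzoate F1. Palladium-catalysed C–O coupling of F1 with 5 (Pd(OAc)2, t-BuXPhos, K3PO4, toluene, 100 °C) should give methyl 2-(2,4-dimethoxy-6-pentylphenoxy)-4-methoxy-6-methylbenzoate F2. Lateral lithiation of F2 with LiN(iPr)2 (2 eq, THF, −78 °C) and acylation with N-methoxy-N-methylhexanamide should give methyl 2-(2,4-dimethoxy-6-pentylphenoxy)-4-methoxy-6-(2-oxoheptyl)benzoate F3. TsOH in hot toluene closes F3 to 8-(2,4-dimethoxy-6-pentylphenoxy)-6-methoxy-3-pentyl-1H-isochromen-1-one F4, and BBr3 cleaves all three methyl ethers of F4 to give 14. The price is a coupling at a crowded phenol oxygen, which the main route avoids.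

**Step 4.** Addition of the hindered phenol to an internal alkynoate may be sluggish, and the amine may instead isomerise 6 to the allenoate and oligomerise it. A mixture of alkene isomers would not matter. Fallback, from 5 back to 7: addition–elimination of the potassium phenoxide of 5 (K2CO3, DMF, 60 °C) on purchasable methyl (E)-3-chlorobut-2-enoate, a vinylic substitution instead of an alkyne addition. This fallback makes no new compound (F0).

**Step 5.** The anion of 8 may add to C4 of a second molecule of 8 faster than it is alkylated, ring metalation may compete, and some dialkylation is possible. Fallback, from iodide 9 back to 10: the dianion of purchasable 4-hydroxy-6-methyl-2H-pyran-2-one (LiN(iPr)2, 2.2 eq, THF–DMPU) is alkylated with 9 at the methyl carbon to give 4-hydroxy-6-pentyl-2H-pyran-2-one F5, which Me2SO4 and K2CO3 in acetone methylate on oxygen to 10. The dianion is more nucleophilic and cannot act as an electrophile.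

**Step 3.** The peracid may oxidise the electron-rich ring or the product phenol, and hydride migration would lead to the carboxylic acid instead of the formate. Fallback, from 2 back to 5, without any aldehyde: NBS in MeCN brominates the same ring position of 2 to give 2-bromo-1,5-dimethoxy-3-pentylbenzene F6. Bromine–lithium exchange on F6 with n-BuLi at −78 °C and trapping with B(OMe)3 gives dimethyl (2,4-dimethoxy-6-pentylphenyl)boronate F7, which H2O2 and NaOH oxidise to 5.

## Further compounds

F1 | step 6 | methyl 4-methoxy-2-methyl-6-[(trifluoromethylsulfonyl)oxy]benzoate | COC(=O)c1c(C)cc(OC)cc1OS(=O)(=O)C(F)(F)F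
F2 | step 6 | methyl 2-(2,4-dimethoxy-6-pentylphenoxy)-4-methoxy-6-methylbenzoate | COC(=O)c1c(C)cc(OC)cc1Oc1c(OC)cc(OC)cc1CCCCC
F3 | step 6 | methyl 2-(2,4-dimethoxy-6-pentylphenoxy)-4-methoxy-6-(2-oxoheptyl)benzoate | COC(=O)c1c(CC(=O)CCCCC)cc(OC)cc1Oc1c(OC)cc(OC)cc1CCCCC
F4 | step 6 | 8-(2,4-dimethoxy-6-pentylphenoxy)-6-methoxy-3-pentyl-1H-isochromen-1-one | CCCCCc1cc2cc(OC)cc(Oc3c(OC)cc(OC)cc3CCCCC)c2c(=O)o1
F0 | step 4 | none | none
F5 | step 5 | 4-hydroxy-6-pentyl-2H-pyran-2-one | CCCCCc1cc(O)cc(=O)o1
F6 | step 3 | 2-bromo-1,5-dimethoxy-3-pentylbenzene | CCCCCc1cc(OC)cc(OC)c1Br
F7 | step 3 | dimethyl (2,4-dimethoxy-6-pentylphenyl)boronate | CCCCCc1cc(OC)cc(OC)c1B(OC)OC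
A1 | alternative 1 | 2-(2,4-dimethoxy-6-pentylphenoxy)-6-(hept-1-yn-1-yl)-4-methoxybenzoic acid | CCCCCC#Cc1cc(OC)cc(Oc2c(OC)cc(OC)cc2CCCCC)c1C(=O)O
A2 | alternative 1 | 3-(hept-1-yn-1-yl)-5-methoxy-2-(trimethylsilyl)phenyl trifluoromethanesulfonate | CCCCCC#Cc1cc(OC)cc(OS(=O)(=O)C(F)(F)F)c1[Si](C)(C)C
A3 | alternative 1 | carbon dioxide | O=C=O
A4 | alternative 2 | methyl 2-(2,4-dimethoxy-6-pentylphenoxy)-4-hydroxy-6-methylbenzoate | COC(=O)c1c(C)cc(O)cc1Oc1c(OC)cc(OC)cc1CCCCC
A5 | alternative 2 | methyl 3-(2,4-dimethoxy-6-pentylphenoxy)prop-2-ynoate | COC(=O)C#COc1c(OC)cc(OC)cc1CCCCC
A6 | alternative 2 | (E)-4-methoxy-2-(trimethylsilyloxy)penta-1,3-diene | C=C(O[Si](C)(C)C)/C=C(/OC)C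
A7 | alternative 3 | 8-(4-ethoxy-2-hydroxy-6-pentylphenoxy)-6-methoxy-3-pentyl-1H-isochromen-1-one | CCCCCc1cc2cc(OC)cc(Oc3c(O)cc(OCC)cc3CCCCC)c2c(=O)o1
A8 | alternative 3 | (E)-1-diazo-3-{[(6-methoxy-1-oxo-3-pentyl-1H-isochromen-8-yl)oxy]methylidene}octan-2-one | CCCCC/C(=C\Oc1cc(OC)cc2cc(CCCCC)oc(=O)c12)C(=O)C=[N+]=[N-]
A9 | alternative 3 | ethoxyethyne | CCOC#C
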